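**Strategy**

The benzofuran is cut at two furan bonds, C3–C3a and O1–C2. This works because O1 and C3a are the oxygen and an ortho carbon of a ring A phenol, whereas C2 and C3 derive from the C=O carbon and the neighbouring CH2 of a ketone that carries ring B and, on that CH2, the future formyl carbon masked as a dioxolane. An O-aryl ketoxime ether uniting both halves is treated with acid: in one operation a [3,3] shift forms C3–C3a, the phenol oxygen closes the furan at O1–C2 with expulsion of ammonia, and the 2-aryl-3-formylbenzofuran core results. The precursor's ring A is symmetric, so only one regiochemical outcome exists.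

Key step: step 7

Remark: ketone 6 is assumed to be purchasable (otherwise BnBr/K2CO3 on 2,4-dihydroxyacetophenone adds one step); MesSO2ONH2 is a reagent made fresh from its commercial N-Boc derivative with CF3CO2H; the target has no stereocentre, and the C=C and C=N geometries on the way do not affect the outcome.

**Route**

Step 1
Reactants: 1 4-hydroxy-2,6-dimethoxybenzaldehyde; 2 methyl (triphenylphosphoranylidene)acetate
Product: 3 methyl (2E)-3-(4-hydroxy-2,6-dimethoxyphenyl)prop-2-enoate
Conditions: 2 (1.3 equiv), PhMe, 110 °C
Reagents that add atoms: none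
Why: A Wittig olefination with a stabilized ylide should convert the hindered, electron-rich aldehyde on heating without protecting the phenol, and the E geometry it gives is erased in step 2.

Step 2
Reactants: 3 methyl (2E)-3-(4-hydroxy-2,6-dimethoxyphenyl)prop-2-enoate
Product: 4 methyl 3-(4-hydroxy-2,6-dimethoxyphenyl)propanoate
Conditions: H2 (1 atm), 10% Pd/C, MeOH, rt
Reagents that add atoms: none
Why: Catalytic hydrogenation of a cinnamate C=C is reliable and leaves the phenol, the aryl methyl ethers and the ester untouched.

Step 3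
Reactants: 4 methyl 3-(4-hydroxy-2,6-dimethoxyphenyl)propanoate
Product: 5 methyl 3-[4-(aminooxy)-2,6-dimethoxyphenyl]propanoate
Conditions: KOt-Bu (1.0 equiv), THF, 0 °C; then MesSO2ONH2 (1.2 equiv), CH2Cl2, 0 °C; used at once
Reagents that add atoms: O-(mesitylsulfonyl)hydroxylamine, Cc1cc(C)c(S(=O)(=O)ON)c(C)c1
Why: Electrophilic amination of a phenoxide at oxygen by an O-sulfonylhydroxylamine (substitution at nitrogen with sulfonate as leaving group) should give the O-arylhydroxylamine, and one equivalent of base deprotonates only the phenol so the ester is not touched.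

Step 4
Reactants: 6 1-[2,4-bis(benzyloxy)phenyl]ethan-1-one; 7 methyl formate
Product: 8 sodium (1Z)-3-[2,4-bis(benzyloxy)phenyl]-3-oxoprop-1-en-1-olate
Conditions: NaOMe (1.1 equiv), HCO2Me (5 equiv), THF, 0 °C → rt; salt collected by filtration
Reagents that add atoms: sodium methoxide, [Na+].[O-]C
Why: A crossed Claisen condensation of the methyl ketone enolate with the non-enolizable formate should be driven to completion by precipitation of the chelated sodium enolate, and benzyl ethers are inert to methoxide.

Step 5
Reactants: 8 sodium (1Z)-3-[2,4-bis(benzyloxy)phenyl]-3-oxoprop-1-en-1-olate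
Product: 9 1-[2,4-bis(benzyloxy)phenyl]-2-(1,3-dioxolan-2-yl)ethan-1-one
Conditions: HOCH2CH2OH (3 equiv), TsOH·H2O (1.2 equiv), PhH, reflux, azeotropic removal of water
Reagents that add atoms: ethylene glycol, OCCO
Why: Acid-catalysed acetalization of the liberated β-keto aldehyde should occur only at the formyl carbon, since the hindered, donor-substituted aryl ketone is far less electrophilic, and the cyclic acetal recloses if it opens to the enol ether.

Step 6
Reactants: 5 methyl 3-[4-(aminooxy)-2,6-dimethoxyphenyl]propanoate; 9 1-[2,4-bis(benzyloxy)phenyl]-2-(1,3-dioxolan-2-yl)ethan-1-one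
Product: 10 methyl 3-{4-[({(1E)-1-[2,4-bis(benzyloxy)phenyl]-2-(1,3-dioxolan-2-yl)ethylidene}amino)oxy]-2,6-dimethoxyphenyl}propanoate
Conditions: C5H5N·HCl (1 equiv), pyridine–MeOH, 3 Å MS, 60 °C
Reagents that add atoms: none
Why: Oxime ether formation by condensation of the O-arylhydroxylamine with the ketone under pyridinium buffering should place nitrogen on the ketone carbon only, because the dioxolane does not exchange at this acidity, and this fixes which carbon becomes C2.

Step 7
Reactants: 10 methyl 3-{4-[({(1E)-1-[2,4-bis(benzyloxy)phenyl]-2-(1,3-dioxolan-2-yl)ethylidene}amino)oxy]-2,6-dimethoxyphenyl}propanoate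
Product: 12 methyl 3-{2-[2,4-bis(benzyloxy)phenyl]-3-formyl-4,6-dimethoxy-1-benzofuran-5-yl}propanoate, via benzofuran dioxolane acetal 11 (not isolated)
Conditions: MsOH (3 equiv), THF, 50 °C; then 1 M aq. HCl, THF, rt
Reagents that add atoms: water, O
Why: MsOH protonates the oxime nitrogen and equilibrates 10 with its N-aryloxy enamine, which undergoes a [3,3]-sigmatropic shift that breaks the weak N–O bond and joins the α-carbon (C3) to an ortho carbon of ring A (C3a), after which tautomerization restores the phenol next to a protonated ketimine. The closest known reaction type is the acid-promoted rearrangement of O-aryl ketoxime ethers to benzofurans, the oxygen counterpart of the Fischer indole synthesis. The furan ring closes by 5-exo-trig addition of the phenol oxygen to the iminium carbon (O1–C2), and loss of ammonia as its mesylate salt aromatizes it to 11. No stereocentre is formed. Three selectivities are needed: the enamine can form only toward the dioxolane-bearing CH2 because the other ketone substituent is ring B, the two ortho carbons of the symmetric ring A are equivalent and each is activated by an ortho and a para methoxy group, and closure at the iminium carbon is favoured over closure at the acetal carbon because the cyclic acetal ionizes only reversibly whereas ammonia loss is irreversible. Aqueous acid in the work-up should then hydrolyse the dioxolane of 11 to the aldehyde 12 while the ester, the benzyl ethers and the methyl ethers are left alone.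

Step 8
Reactants: 12 methyl 3-{2-[2,4-bis(benzyloxy)phenyl]-3-formyl-4,6-dimethoxy-1-benzofuran-5-yl}propanoate
Product: 13 methyl 3-[2-(2,4-dihydroxyphenyl)-3-formyl-4-hydroxy-6-methoxy-1-benzofuran-5-yl]propanoate
Conditions: BCl3 (8 equiv), C6HMe5 (6 equiv), CH2Cl2, −78 → 0 °C; then aq. NaHCO3
Reagents that add atoms: none
Why: Lewis acid ether cleavage by BCl3 should remove both benzyl groups (the benzyl cations are trapped by pentamethylbenzene) and, through chelation between the formyl oxygen and the adjacent C4 methoxy oxygen, cleave that methyl ether alone, since the C6 methoxy group has no neighbouring carbonyl and the methyl ester is slow to react at this temperature.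

Step 9
Reactants: 13 methyl 3-[2-(2,4-dihydroxyphenyl)-3-formyl-4-hydroxy-6-methoxy-1-benzofuran-5-yl]propanoate
Product: 14 methyl 3-{2-(2,4-dihydroxyphenyl)-3-[(E)-(2,2-dimethylhydrazinylidene)methyl]-4-hydroxy-6-methoxy-1-benzofuran-5-yl}propanoate
Conditions: Me2NNH2 (3 equiv), AcOH (cat.), MeOH, 40 °C
Reagents that add atoms: 1,1-dimethylhydrazine, CN(C)N
Why: Hydrazone formation masks the aldehyde as a C=N unit that carries no leaving group on carbon, so it cannot be ionized by the ring B phenoxides or attacked by MeMgBr in step 10, as an O,O-acetal could be.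

Step 10
Reactants: 14 methyl 3-{2-(2,4-dihydroxyphenyl)-3-[(E)-(2,2-dimethylhydrazinylidene)methyl]-4-hydroxy-6-methoxy-1-benzofuran-5-yl}propanoate
Product: 16 2-(2,4-dihydroxyphenyl)-4-hydroxy-5-(3-hydroxy-3-methylbutyl)-6-methoxy-1-benzofuran-3-carbaldehyde, via tertiary alcohol hydrazone 15 (not isolated)
Conditions: MeMgBr (10 equiv), THF, 0 °C → rt; then sat. aq. (CO2H)2, THF–EtOAc, rt; NaHCO3 wash
Reagents that add atoms: methylmagnesium bromide, C[Mg]Br; water, O
Why: After the three phenols are deprotonated, double Grignard addition of MeMgBr to the methyl ester should give the tertiary alcohol while the N,N-dimethylhydrazone stays inert, and mild aqueous acid hydrolysis of the hydrazone, assisted by the ortho hydroxyl of ring B, should then release the aldehyde without ionizing the tertiary alcohol.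

**Compound list**

1 | 4-hydroxy-2,6-dimethoxybenzaldehyde | COc1cc(O)cc(OC)c1C=O | starting material
2 | methyl (triphenylphosphoranylidene)acetate | COC(=O)C=P(c1ccccc1)(c1ccccc1)c1ccccc1 | starting material
3 | methyl (2E)-3-(4-hydroxy-2,6-dimethoxyphenyl)prop-2-enoate | COC(=O)/C=C/c1c(OC)cc(O)cc1OC | intermediate
4 | methyl 3-(4-hydroxy-2,6-dimethoxyphenyl)propanoate | COC(=O)CCc1c(OC)cc(O)cc1OC | intermediate
5 | methyl 3-[4-(aminooxy)-2,6-dimethoxyphenyl]propanoate | COC(=O)CCc1c(OC)cc(ON)cc1OC | intermediate
6 | 1-[2,4-bis(benzyloxy)phenyl]ethan-1-one | CC(=O)c1ccc(OCc2ccccc2)cc1OCc1ccccc1 | starting material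
7 | methyl formate | COC=O | starting material
8 | sodium (1Z)-3-[2,4-bis(benzyloxy)phenyl]-3-oxoprop-1-en-1-olate | [Na+].[O-]/C=C\C(=O)c1ccc(OCc2ccccc2)cc1OCc1ccccc1 | intermediate
9 | 1-[2,4-bis(benzyloxy)phenyl]-2-(1,3-dioxolan-2-yl)ethan-1-one | O=C(CC1OCCO1)c1ccc(OCc2ccccc2)cc1OCc1ccccc1 | intermediate
10 | methyl 3-{4-[({(1E)-1-[2,4-bis(benzyloxy)phenyl]-2-(1,3-dioxolan-2-yl)ethylidene}amino)oxy]-2,6-dimethoxyphenyl}propanoate | COC(=O)CCc1c(OC)cc(O/N=C(/c2ccc(OCc3ccccc3)cc2OCc2ccccc2)CC2OCCO2)cc1OC | intermediate
11 | methyl 3-{2-[2,4-bis(benzyloxy)phenyl]-3-(1,3-dioxolan-2-yl)-4,6-dimethoxy-1-benzofuran-5-yl}propanoate (formed in the flask in step 7) | COC(=O)CCc1c(OC)cc2oc(-c3ccc(OCc4ccccc4)cc3OCc3ccccc3)c(C3OCCO3)c2c1OC | intermediate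
12 | methyl 3-{2-[2,4-bis(benzyloxy)phenyl]-3-formyl-4,6-dimethoxy-1-benzofuran-5-yl}propanoate | COC(=O)CCc1c(OC)cc2oc(-c3ccc(OCc4ccccc4)cc3OCc3ccccc3)c(C=O)c2c1OC | intermediate
13 | methyl 3-[2-(2,4-dihydroxyphenyl)-3-formyl-4-hydroxy-6-methoxy-1-benzofuran-5-yl]propanoate | COC(=O)CCc1c(OC)cc2oc(-c3ccc(O)cc3O)c(C=O)c2c1O | intermediate
14 | methyl 3-{2-(2,4-dihydroxyphenyl)-3-[(E)-(2,2-dimethylhydrazinylidene)methyl]-4-hydroxy-6-methoxy-1-benzofuran-5-yl}propanoate | COC(=O)CCc1c(OC)cc2oc(-c3ccc(O)cc3O)c(/C=N/N(C)C)c2c1O | intermediate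
15 | 2-(2,4-dihydroxyphenyl)-3-[(E)-(2,2-dimethylhydrazinylidene)methyl]-5-(3-hydroxy-3-methylbutyl)-6-methoxy-1-benzofuran-4-ol (formed in the flask in step 10) | CC(C)(O)CCc1c(OC)cc2oc(-c3ccc(O)cc3O)c(/C=N/N(C)C)c2c1O | intermediate
16 | 2-(2,4-dihydroxyphenyl)-4-hydroxy-5-(3-hydroxy-3-methylbutyl)-6-methoxy-1-benzofuran-3-carbaldehyde | COc1cc2oc(-c3ccc(O)cc3O)c(C=O)c2c(O)c1CCC(C)(C)O | target

**Step count and risks**

Total steps: 10. Longest linear sequence: 8 steps (steps 1, 2, 3, 6, 7, 8, 9, 10); the ring B ketone branch (steps 4 and 5) joins at step 6.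

Steps most likely to fail:

1. Step 7. In the strong acid the acetal may ionize before the rearrangement is complete, so that the freed oxocarbenium carbon captures the new phenol oxygen (furan closure on the wrong carbon) or alkylates the very electron-rich ring A; benzyl groups may also be lost. The fallback sets out from 10 and triggers the same [3,3] shift by N-acylation instead of protonation. (CF3CO)2O and DMAP in CH2Cl2 at 0 °C to rt should take 10 through its N-trifluoroacetyl enamine to the ring-closed aminal methyl 3-{2-[2,4-bis(benzyloxy)phenyl]-3-(1,3-dioxolan-2-yl)-4,6-dimethoxy-2-(2,2,2-trifluoroacetamido)-2,3-dihydro-1-benzofuran-5-yl}propanoate F1, with the acetal intact because no free acid is present. TsOH·H2O in wet THF should then expel trifluoroacetamide, aromatize the ring and hydrolyse the dioxolane, which brings the route back at 12.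

2. Step 8. The chelate that directs demethylation is seven-membered, so cleavage of the C4 methyl ether may be slow or unselective; benzyl cations may C-alkylate the electron-rich rings despite the scavenger, and the ester may be attacked on warming. The fallback sets out from 12 and separates the two deprotections. Hydrogenolysis (H2, 10% Pd/C, EtOAc, rt, stopped after uptake of two equivalents) should give methyl 3-[2-(2,4-dihydroxyphenyl)-3-formyl-4,6-dimethoxy-1-benzofuran-5-yl]propanoate F2. Chelation-assisted demethylation by iodide with MgI2·OEt2 in PhMe–Et2O at 60 °C should then cleave only the methyl ether next to the formyl group, which brings the route back at 13.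

3. Step 3. The electron-rich phenoxide may be aminated on carbon or oxidized instead of aminated on oxygen, and the O-arylhydroxylamine may decompose on isolation. The fallback sets out from 4 and forms the aryl C–O bond by cross-coupling. (CF3SO2)2O and pyridine in CH2Cl2 should give methyl 3-{2,6-dimethoxy-4-[(trifluoromethanesulfonyl)oxy]phenyl}propanoate F3. C–O coupling with ethyl N-hydroxyacetimidate ([Pd(allyl)Cl]2, t-BuBrettPhos, Cs2CO3, PhMe, 65 °C) should give ethyl (1E)-N-[3,5-dimethoxy-4-(3-methoxy-3-oxopropyl)phenoxy]ethanimidate F4. Hydrolysis with aq. HCl in dioxane at rt, followed by NaHCO3, brings the route back at 5.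

**Further compounds**

F1 | step 7 | methyl 3-{2-[2,4-bis(benzyloxy)phenyl]-3-(1,3-dioxolan-2-yl)-4,6-dimethoxy-2-(2,2,2-trifluoroacetamido)-2,3-dihydro-1-benzofuran-5-yl}propanoate (racemic, mixture of C2/C3 diastereomers; both centres vanish on aromatization) | COC(=O)CCc1c(OC)cc2OC(NC(=O)C(F)(F)F)(c3ccc(OCc4ccccc4)cc3OCc3ccccc3)C(C3OCCO3)c2c1OC
F2 | step 8 | methyl 3-[2-(2,4-dihydroxyphenyl)-3-formyl-4,6-dimethoxy-1-benzofuran-5-yl]propanoate | COC(=O)CCc1c(OC)cc2oc(-c3ccc(O)cc3O)c(C=O)c2c1OC
F3 | step 3 | methyl 3-{2,6-dimethoxy-4-[(trifluoromethanesulfonyl)oxy]phenyl}propanoate | COC(=O)CCc1c(OC)cc(OS(=O)(=O)C(F)(F)F)cc1OC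
F4 | step 3 | ethyl (1E)-N-[3,5-dimethoxy-4-(3-methoxy-3-oxopropyl)phenoxy]ethanimidate | CCO/C(C)=N/Oc1cc(OC)c(CCC(=O)OC)c(OC)c1
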